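**Retrosynthetic overview**
1. The strategy rests on ring A, the phenethyl ring (C1 = CH2CH2O chain, C2 = benzylic CH2, C3 = Br, C4 and C5 = O, C6 = H): the bromine carbon C3 lies between the benzylated carbon C2 and the oxygenated carbon C4, which is the pattern a carbon nucleophile and Br+ leave on a 3-alkoxyaryne.
2. Endgame, read backwards: hydrolysis of four MOM ethers, O-sulfation of the one free (primary) hydroxyl, desilylation.
3. Key disconnection: the C2–CH2 and C3–Br bonds of ring A are cut together, giving the C2–C3 aryne of a bis-MOM phenethyl silyl ether (from its 2-bromide), a ring B benzylmagnesium chloride (2,3-dibromo-4,5-bis-MOM) and a Br+ donor.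
4. The aryne precursor comes from hydroxytyrosol (MOM, TIPS, NBS); the Grignard reagent comes from 5-bromovanillin (bromination, demethylation, MOM, reduction, chlorination, Mg insertion).
5. No ring is formed at any stage (both benzene rings are bought), and the target has no stereocentre.

Key step: step 10

Assumption: the target is made and isolated as the free alkyl hydrogen sulfate exactly as drawn; ring B is the 2,3-dibromo-4,5-dioxygenated benzyl ring.

**Route**

Step 1
Reactants: 1 hydroxytyrosol, 2-(3,4-dihydroxyphenyl)ethanol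
Product: 2 2-[3,4-bis(methoxymethoxy)phenyl]ethanol
Conditions: MOMCl (2.3 equiv), K2CO3, acetone, 0 °C → rt, under N2
Reagents that add atoms: chloromethyl methyl ether (MOMCl), COCCl
Why: Williamson-type O-alkylation of the two phenoxides; carbonate deprotonates the phenols but not the much less acidic primary alcohol, so the side-chain hydroxyl should stay free.

Step 2
Reactants: 2 2-[3,4-bis(methoxymethoxy)phenyl]ethanol
Product: 3 {2-[3,4-bis(methoxymethoxy)phenyl]ethoxy}triisopropylsilane
Conditions: TIPSCl, imidazole, DMF, rt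
Reagents that add atoms: chlorotriisopropylsilane (TIPSCl), CC(C)[Si](Cl)(C(C)C)C(C)C
Why: Silylation of the primary alcohol; the bulky silyl ether tolerates amide base and Grignard reagents and keeps the chain oxygen from adding to the later aryne.

Step 3
Reactants: 3 {2-[3,4-bis(methoxymethoxy)phenyl]ethoxy}triisopropylsilane
Product: 4 {2-[2-bromo-4,5-bis(methoxymethoxy)phenyl]ethoxy}triisopropylsilane
Conditions: NBS (1.05 equiv), solid NaHCO3, MeCN, 0 °C → rt, dark
Reagents that add atoms: N-bromosuccinimide (NBS), O=C1CCC(=O)N1Br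
Why: Electrophilic aromatic bromination; the site para to the C3 oxygen and ortho to the chain is the most activated unhindered position of a 3,4-dialkoxyphenethyl ring, and buffered NBS should spare the MOM acetals and the silyl ether.

Step 4
Reactants: 5 5-bromovanillin, 3-bromo-4-hydroxy-5-methoxybenzaldehyde
Product: 6 5,6-dibromovanillin, 2,3-dibromo-4-hydroxy-5-methoxybenzaldehyde
Conditions: Br2 (1.1 equiv), Fe powder (cat.), AcOH, rt
Reagents that add atoms: bromine, BrBr
Why: Lewis-acid-assisted electrophilic aromatic bromination; with C5 blocked, the position para to the methoxy group (C6) is the one that should be brominated.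

Step 5
Reactants: 6 5,6-dibromovanillin
Product: 7 2,3-dibromo-4,5-dihydroxybenzaldehyde
Conditions: AlCl3, pyridine, CH2Cl2, reflux; then cold dilute aq HCl
Reagents that add atoms: none
Why: Chelation-assisted O-demethylation; the aluminium phenoxide of the free 4-OH binds the neighbouring methoxy oxygen, and pyridine removes the methyl group by SN2 attack.

Step 6
Reactants: 7 2,3-dibromo-4,5-dihydroxybenzaldehyde
Product: 8 2,3-dibromo-4,5-bis(methoxymethoxy)benzaldehyde
Conditions: MOMCl (3 equiv), iPr2NEt, CH2Cl2, 0 °C → rt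
Reagents that add atoms: chloromethyl methyl ether (MOMCl), COCCl
Why: Acetal-forming O-alkylation of both acidic phenols under amine base; the aldehyde and aryl bromides do not react.

Step 7
Reactants: 8 2,3-dibromo-4,5-bis(methoxymethoxy)benzaldehyde
Product: 9 [2,3-dibromo-4,5-bis(methoxymethoxy)phenyl]methanol
Conditions: NaBH4, MeOH–THF, 0 °C
Reagents that add atoms: none
Why: Borohydride reduction of the aldehyde to the benzylic alcohol; aryl bromides and MOM acetals are inert to NaBH4.

Step 8
Reactants: 9 [2,3-dibromo-4,5-bis(methoxymethoxy)phenyl]methanol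
Product: 11 2,3-dibromo-4,5-bis(methoxymethoxy)benzyl chloride, via benzyl mesylate 10 (not isolated)
Conditions: MsCl, Et3N, LiCl, THF, 0 °C → rt
Reagents that add atoms: lithium chloride, [Li+].[Cl-]; methanesulfonyl chloride, CS(=O)(=O)Cl (its mesyl group stays only in 10, its chloride joins the chloride pool)
Why: Mesylation followed by SN2 displacement with chloride in the same flask; no acid is generated free, so the MOM acetals should survive.

Step 9
Reactants: 11 2,3-dibromo-4,5-bis(methoxymethoxy)benzyl chloride
Product: 12 [2,3-dibromo-4,5-bis(methoxymethoxy)benzyl]magnesium chloride (ether solution, titrated, used at once)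
Conditions: Mg turnings (excess, activated), Et2O with a little THF, 0 °C, slow addition at high dilution
Reagents that add atoms: magnesium, [Mg]
Why: Grignard formation by oxidative insertion of magnesium; the benzylic C–Cl bond reacts far faster than aryl C–Br bonds at 0 °C (ring-brominated benzylmagnesium halides are standard reagents), and slow dilute addition holds back Wurtz homocoupling.

Step 10
Reactants: 4 {2-[2-bromo-4,5-bis(methoxymethoxy)phenyl]ethoxy}triisopropylsilane; 12 [2,3-dibromo-4,5-bis(methoxymethoxy)benzyl]magnesium chloride (2.5 equiv)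
Product: 16 {2-[3-bromo-2-(2,3-dibromo-4,5-bis(methoxymethoxy)benzyl)-4,5-bis(methoxymethoxy)phenyl]ethoxy}triisopropylsilane, via 3-lithio aryl bromide 13 (not isolated), via aryne 14 (not isolated), via arylmagnesium chloride 15 (not isolated)
Conditions: lithium 2,2,6,6-tetramethylpiperidide (LiTMP, 1.2 equiv) added slowly to 4 and 12, THF–Et2O, −78 °C; −78 → 0 °C; re-cooled to −78 °C and transferred into excess BrCl2C–CCl2Br, then rt
Reagents that add atoms: 1,2-dibromo-1,1,2,2-tetrachloroethane, ClC(Cl)(Br)C(Cl)(Cl)Br
Why: LiTMP removes H3 of 4, the only ring hydrogen flanked by bromine and an OMOM group, and the 3-metallo-2-bromoarene 13 loses metal bromide on warming, so only the C2–C3 aryne 14 can form. The C4 oxygen next to the aryne polarises the strained triple bond so that the benzyl carbanion of 12 attacks C2, the carbon remote from oxygen, and magnesium ends up on C3, where it is held by induction and by chelation to the MOM oxygen until the arylmagnesium 15 meets the positive-bromine donor. The closest known reaction type is the carbomagnesiation of 3-alkoxyarynes generated by amide-base dehydrohalogenation, followed by halogen quench of the 2-alkoxyarylmagnesium. No ring is closed and no stereocentre is created. The selectivity needed is the sense of addition (carbon at C2, bromine at C3), secured by the C4 alkoxy group and by the single acidic hydrogen of 4; ring B of 12 has no hydrogen ortho to bromine, so it cannot give a competing aryne by deprotonation. The silyl ether keeps the side-chain oxygen from closing a dihydrobenzofuran onto C2.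

Step 11
Reactants: 16 {2-[3-bromo-2-(2,3-dibromo-4,5-bis(methoxymethoxy)benzyl)-4,5-bis(methoxymethoxy)phenyl]ethoxy}triisopropylsilane
Product: 17 2-[3-bromo-2-(2,3-dibromo-4,5-bis(methoxymethoxy)benzyl)-4,5-bis(methoxymethoxy)phenyl]ethanol
Conditions: TBAF, THF, 0 °C → rt
Reagents that add atoms: none
Why: Fluoride-driven desilylation (strong Si–F bond); MOM acetals, aryl bromides and the diarylmethane are inert to TBAF.

Step 12
Reactants: 17 2-[3-bromo-2-(2,3-dibromo-4,5-bis(methoxymethoxy)benzyl)-4,5-bis(methoxymethoxy)phenyl]ethanol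
Product: 19 sodium 2-[3-bromo-2-(2,3-dibromo-4,5-bis(methoxymethoxy)benzyl)-4,5-bis(methoxymethoxy)phenyl]ethyl sulfate, via pyridinium alkyl sulfate 18 (not isolated)
Conditions: SO3·pyridine, pyridine, rt → 40 °C; then aq NaHCO3
Reagents that add atoms: sulfur trioxide–pyridine complex, O=S(=O)([O-])[n+]1ccccc1; sodium hydrogen carbonate, [Na+].OC([O-])=O
Why: O-sulfonation of an alcohol by the SO3–pyridine complex followed by cation exchange; every phenol is still an acetal, so only the primary hydroxyl can be sulfated.

Step 13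
Reactants: 19 sodium 2-[3-bromo-2-(2,3-dibromo-4,5-bis(methoxymethoxy)benzyl)-4,5-bis(methoxymethoxy)phenyl]ethyl sulfate
Product: 20 2-[3-bromo-2-(2,3-dibromo-4,5-dihydroxybenzyl)-4,5-dihydroxyphenyl]ethyl hydrogen sulfate (target CNP0136879.0)
Conditions: 1 M aq HCl–MeOH (3:1, degassed), 0 °C → rt; C18 desalting (H2O → aq MeCN), freeze-drying
Reagents that add atoms: none
Why: Acid hydrolysis of the four aryl MOM acetals; a primary alkyl sulfate monoester is hydrolysed by dilute aqueous acid only on heating, and the water-rich medium suppresses the solvolytic loss of SO3 that dry ethereal acid would cause, so the sulfate should survive and the product should be obtained as the free acid.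

**Compound list**
1 | hydroxytyrosol, 2-(3,4-dihydroxyphenyl)ethanol | OCCc1ccc(O)c(O)c1 | starting material
2 | 2-[3,4-bis(methoxymethoxy)phenyl]ethanol | OCCc1ccc(OCOC)c(OCOC)c1 | intermediate
3 | {2-[3,4-bis(methoxymethoxy)phenyl]ethoxy}triisopropylsilane | CC(C)[Si](OCCc1ccc(OCOC)c(OCOC)c1)(C(C)C)C(C)C | intermediate
4 | {2-[2-bromo-4,5-bis(methoxymethoxy)phenyl]ethoxy}triisopropylsilane | CC(C)[Si](OCCc1cc(OCOC)c(OCOC)cc1Br)(C(C)C)C(C)C | intermediate
5 | 5-bromovanillin | COc1cc(C=O)cc(Br)c1O | starting material
6 | 5,6-dibromovanillin, 2,3-dibromo-4-hydroxy-5-methoxybenzaldehyde | COc1cc(C=O)c(Br)c(Br)c1O | intermediate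
7 | 2,3-dibromo-4,5-dihydroxybenzaldehyde | O=Cc1cc(O)c(O)c(Br)c1Br | intermediate
8 | 2,3-dibromo-4,5-bis(methoxymethoxy)benzaldehyde | COCOc1cc(C=O)c(Br)c(Br)c1OCOC | intermediate
9 | [2,3-dibromo-4,5-bis(methoxymethoxy)phenyl]methanol | COCOc1cc(CO)c(Br)c(Br)c1OCOC | intermediate
10 | 2,3-dibromo-4,5-bis(methoxymethoxy)benzyl methanesulfonate | COCOc1cc(COS(C)(=O)=O)c(Br)c(Br)c1OCOC | intermediate
11 | 2,3-dibromo-4,5-bis(methoxymethoxy)benzyl chloride | COCOc1cc(CCl)c(Br)c(Br)c1OCOC | intermediate
12 | [2,3-dibromo-4,5-bis(methoxymethoxy)benzyl]magnesium chloride | COCOc1cc(C[Mg]Cl)c(Br)c(Br)c1OCOC | intermediate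
13 | {2-[2-bromo-3-lithio-4,5-bis(methoxymethoxy)phenyl]ethoxy}triisopropylsilane | CC(C)[Si](OCCc1cc(OCOC)c(OCOC)c([Li])c1Br)(C(C)C)C(C)C | intermediate
14 | 3,4-bis(methoxymethoxy)-6-[2-(triisopropylsilyloxy)ethyl]benzyne (triple bond C2–C3 of ring A) | CC(C)[Si](OCCC1=CC(OCOC)=C(OCOC)C#C1)(C(C)C)C(C)C | intermediate
15 | [2-(2,3-dibromo-4,5-bis(methoxymethoxy)benzyl)-5,6-bis(methoxymethoxy)-3-(2-triisopropylsilyloxyethyl)phenyl]magnesium chloride | CC(C)[Si](OCCc1cc(OCOC)c(OCOC)c([Mg]Cl)c1Cc1cc(OCOC)c(OCOC)c(Br)c1Br)(C(C)C)C(C)C | intermediate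
16 | {2-[3-bromo-2-(2,3-dibromo-4,5-bis(methoxymethoxy)benzyl)-4,5-bis(methoxymethoxy)phenyl]ethoxy}triisopropylsilane | CC(C)[Si](OCCc1cc(OCOC)c(OCOC)c(Br)c1Cc1cc(OCOC)c(OCOC)c(Br)c1Br)(C(C)C)C(C)C | intermediate
17 | 2-[3-bromo-2-(2,3-dibromo-4,5-bis(methoxymethoxy)benzyl)-4,5-bis(methoxymethoxy)phenyl]ethanol | OCCc1cc(OCOC)c(OCOC)c(Br)c1Cc1cc(OCOC)c(OCOC)c(Br)c1Br | intermediate
18 | pyridinium 2-[3-bromo-2-(2,3-dibromo-4,5-bis(methoxymethoxy)benzyl)-4,5-bis(methoxymethoxy)phenyl]ethyl sulfate | O=S(=O)([O-])OCCc1cc(OCOC)c(OCOC)c(Br)c1Cc1cc(OCOC)c(OCOC)c(Br)c1Br.c1cc[nH+]cc1 | intermediate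
19 | sodium 2-[3-bromo-2-(2,3-dibromo-4,5-bis(methoxymethoxy)benzyl)-4,5-bis(methoxymethoxy)phenyl]ethyl sulfate | O=S(=O)([O-])OCCc1cc(OCOC)c(OCOC)c(Br)c1Cc1cc(OCOC)c(OCOC)c(Br)c1Br.[Na+] | intermediate
20 | 2-[3-bromo-2-(2,3-dibromo-4,5-dihydroxybenzyl)-4,5-dihydroxyphenyl]ethyl hydrogen sulfate | O=S(=O)(O)OCCc1cc(O)c(O)c(Br)c1Cc1cc(O)c(O)c(Br)c1Br | target

**Step count**
Total: 13 steps. Longest linear sequence: 10 steps (5 to 20, steps 4 to 13); the hydroxytyrosol branch (steps 1 to 3) joins at step 10.

**Steps most likely to fail**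

1. Step 10. The aryne may be consumed by paths other than capture by the benzylmagnesium reagent (addition of the amide or of the lithiated bromide 13). Halogen–metal exchange on the vicinal dibromide of ring B may open a second aryne channel. The arylmagnesium may also be protonated before bromine transfer, leaving C3 unbrominated.
Fallback, setting out from 3 and 12 and coming back at 16: the two bonds are made one after the other by known reactions. Iodination of 3 with N-iodosuccinimide in MeCN, at the same position that NBS attacks, should give {2-[2-iodo-4,5-bis(methoxymethoxy)phenyl]ethoxy}triisopropylsilane F1. LiTMP added at −78 °C to F1 in THF containing ZnCl2 (in situ trapping) should metalate the hydrogen between iodine and OMOM and give [2-iodo-5,6-bis(methoxymethoxy)-3-(2-triisopropylsilyloxyethyl)phenyl]zinc chloride F2, a covalent arylzinc that does not eliminate to the aryne. Br2 at low temperature should convert it into {2-[3-bromo-2-iodo-4,5-bis(methoxymethoxy)phenyl]ethoxy}triisopropylsilane F3. Kumada–Corriu coupling of 12 with F3 (PdCl2(dppf), THF, 0 °C) at the C–I bond, which zerovalent palladium enters much faster than any C–Br bond, should then give 16.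

2. Step 9. Magnesium may insert into the aryl C–Br bonds as well as the benzylic C–Cl bond, which on a vicinal dibromide leads on to elimination. The benzylic reagent may also homocouple (Wurtz) or lose titre before use.
Fallback, setting out from 11 and coming back at 16: zinc dust with LiCl in THF inserts into benzylic chlorides while leaving aryl bromides alone and should give [2,3-dibromo-4,5-bis(methoxymethoxy)benzyl]zinc chloride F4. A benzylzinc is too weak a nucleophile for the aryne, so the C–C bond is closed by Negishi coupling (Pd(PPh3)4, THF, rt) with the bromo iodide F3 of the preceding fallback, selectively at its C–I bond, to give 16.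

3. Step 13. Acid-promoted loss of the sulfate (solvolytic SO3 transfer) may compete with acetal hydrolysis if the medium becomes water-poor, and released formaldehyde may condense with the free catechol rings.
Fallback, setting out from 17 and coming back at 20: the sulfate is carried through the acid step as a neutral diester. Alcohol 17 with 1-(2,2,2-trichloroethoxysulfonyl)-2,3-dimethylimidazolium triflate and 1,2-dimethylimidazole in CH2Cl2 should give 2-[3-bromo-2-(2,3-dibromo-4,5-bis(methoxymethoxy)benzyl)-4,5-bis(methoxymethoxy)phenyl]ethyl 2,2,2-trichloroethyl sulfate F5. Moist CF3CO2H in CH2Cl2 at 0 °C should remove the four MOM groups without touching the diester and give 2-[3-bromo-2-(2,3-dibromo-4,5-dihydroxybenzyl)-4,5-dihydroxyphenyl]ethyl 2,2,2-trichloroethyl sulfate F6. Zinc dust with ammonium formate in MeOH should cleave the trichloroethyl group reductively to ammonium 2-[3-bromo-2-(2,3-dibromo-4,5-dihydroxybenzyl)-4,5-dihydroxyphenyl]ethyl sulfate F7. Brief treatment with cold dilute aq HCl and C18 desalting should return the free acid 20.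

**Further compounds**
F1 | step 10 | {2-[2-iodo-4,5-bis(methoxymethoxy)phenyl]ethoxy}triisopropylsilane | CC(C)[Si](OCCc1cc(OCOC)c(OCOC)cc1I)(C(C)C)C(C)C
F2 | step 10 | [2-iodo-5,6-bis(methoxymethoxy)-3-(2-triisopropylsilyloxyethyl)phenyl]zinc chloride | CC(C)[Si](OCCc1cc(OCOC)c(OCOC)c([Zn]Cl)c1I)(C(C)C)C(C)C
F3 | step 10 | {2-[3-bromo-2-iodo-4,5-bis(methoxymethoxy)phenyl]ethoxy}triisopropylsilane | CC(C)[Si](OCCc1cc(OCOC)c(OCOC)c(Br)c1I)(C(C)C)C(C)C
F4 | step 9 | [2,3-dibromo-4,5-bis(methoxymethoxy)benzyl]zinc chloride | COCOc1cc(C[Zn]Cl)c(Br)c(Br)c1OCOC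
F5 | step 13 | 2-[3-bromo-2-(2,3-dibromo-4,5-bis(methoxymethoxy)benzyl)-4,5-bis(methoxymethoxy)phenyl]ethyl 2,2,2-trichloroethyl sulfate | ClC(Cl)(Cl)COS(=O)(=O)OCCc1cc(OCOC)c(OCOC)c(Br)c1Cc1cc(OCOC)c(OCOC)c(Br)c1Br
F6 | step 13 | 2-[3-bromo-2-(2,3-dibromo-4,5-dihydroxybenzyl)-4,5-dihydroxyphenyl]ethyl 2,2,2-trichloroethyl sulfate | ClC(Cl)(Cl)COS(=O)(=O)OCCc1cc(O)c(O)c(Br)c1Cc1cc(O)c(O)c(Br)c1Br
F7 | step 13 | ammonium 2-[3-bromo-2-(2,3-dibromo-4,5-dihydroxybenzyl)-4,5-dihydroxyphenyl]ethyl sulfate | [NH4+].O=S(=O)([O-])OCCc1cc(O)c(O)c(Br)c1Cc1cc(O)c(O)c(Br)c1Br
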